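The ratio of target gained to starting material lost between two readings, the marginal yield 0.191 in the red run from 8.00 h to 15.0 h (a differential selectivity, net of losses, and a reading with its scatter), lets you bracket this flask, which is the red run carried on.

| setting | red | green | flask |
|---|---|---|---|
| starting material | 0.037 M | 0.074 M | 0.037 M |
| reagent in the second phase | 0.0555 M | 0.0555 M | 0.0555 M |
| remark | the very flask that is asked about, followed so far | run made earlier |  |
| time |  |  | 3.0 d |
| volume of the second phase over the first |  |  | 1.0 |

- red (time / h: target / %, starting material / %): 3.00: 6.2, 88.5; 6.00: 11.7, 72.7; 8.00: 14.9, 63.9; 12.0: 18.2, 46.5; 15.0: 19.8, 38.2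
- green (time / h: target / %, starting material / %): 4.00: 5.6, 87.1; 8.00: 9.7, 75.0; 15.0: 13.0, 57.7; 25.0: 16.3, 45.2; 48.0: 18.0, 31.5

(standard deviation of a reading: 0.5 percentage points)

- what is said of target includes product in the second phase
- in the second phase: reagent in the second phase, product in the second phase; everything else is in the first
- charges count per volume of the first phase; a concentration in a rate is the amount of a species over the volume of its own phase; every rate counts per litre of the first phase
- the earlier runs were read with a standard deviation of 0.5 percentage points
- the earlier runs hold the two phases in the same ratio of volumes as the flask asked about

- the target and product in the second phase together standing at 3.0 d, as a percentage of the starting material charged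
- part of the starting material charged that has reacted at 3.0 d

At 15.0 h the red flask holds 38.2% of its charge as starting material and 19.8% as target, and if you carry the decay of that same stretch on at a constant first-order rate, 0.579% is left at 3.0 d, so I reckon 99.4% reacted. If the red marginal yield held to the end, target would reach 27.0%, but the latest green stretch, read in a flask charged with twice the starting material, gives the lower ratio 0.124, and with that ratio target would reach 24.5%, which I take, as an estimate and not a proven bound, for my ceiling. For the floor I take the last red reading, 19.8%, a judgement resting on green's target still rising at 48.0 h, and between floor and ceiling I commit to 22.1%.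

The forecast says 16% and 95%, holding that “green still rises past that point, so loss is probably slower or partly protected in the second phase”; its target stands below my floor.

The flask gives 22.5% and 99.3%, inside the bracket.

    reagent in the reaction phase ⇌ reagent in the second phase, rate k1*([reagent in the reaction phase] - [reagent in the second phase]/K1) per volume of the first phase (partition coefficient = 1.38, kL = 3.08 × 10⁻⁵ s⁻¹)
    starting material + reagent in the reaction phase → target (k = 0.00245 M⁻¹ s⁻¹)
    target ⇌ product in the second phase, rate k3*([target] - [product in the second phase]/K3) per volume of the first phase (partition coefficient = 23.0, kL = 4.61 × 10⁻⁵ s⁻¹)
    target → decomposed product (k = 8.62 × 10⁻⁵ s⁻¹)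
    reagent in the reaction phase → decomposition product (k = 2.26 × 10⁻⁸ s⁻¹)
    target ⇌ isomer of the product (K = 1.10, k = 4.74 × 10⁻⁵ s⁻¹)
    target → over-reaction product (k = 2.41 × 10⁻⁵ s⁻¹)

From the last red reading to 3.0 d this flask's marginal yield averages 0.0729, lower than green's late reading, and on the way target stands at 24.8% at 1.50 d before easing to 22.5%. Now take the same flask stopped at 20 h, where 26.2% of the starting material remains: the red marginal yield, applied to the starting material lost since 15.0 h, gives 22.1%, and that flask stands at 22.2%.

The runs stem from a simulated flask for an exercise; noise was put on by code.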